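The data come from a simulation with made-up constants, noise included.

No rate constant stands beside these flasks, so the constants have to be read off the earlier runs: how high D climbs before its curve bends, and how long it takes to get there.

| flask | Q | L | J | remark | time |
|---|---|---|---|---|---|
| grey | 0.080 M | 0.16 equiv | 2 equiv | run made earlier |  |
| red | 0.080 M | 0.64 equiv | 2 equiv | run made earlier |  |
| amber | 0.057 M | 0.50 equiv | 2 equiv | run made earlier |  |
| north-east | 0.080 M | 0.500 equiv | 2.00 equiv |  | 1.0 h |
| south-east | 0.025 M | 0.500 equiv | 2.00 equiv |  | 1.0 h |
| east | 0.025 M | 0.120 equiv | 0.660 equiv |  | 1.0 h |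
| south-west | 0.025 M | 0.250 equiv | 1.00 equiv |  | 1.0 h |

| run | time / min | D / % |
|---|---|---|
| grey | 5.00 | 2.5 |
| grey | 15.0 | 7.1 |
| grey | 25.0 | 7.0 |
| grey | 40.0 | 10.2 |
| red | 10.0 | 12.3 |
| red | 20.0 | 19.3 |
| red | 30.0 | 24.1 |
| red | 40.0 | 27.2 |
| amber | 3.00 | 2.7 |
| amber | 8.00 | 6.8 |
| amber | 20.0 | 12.9 |
| amber | 40.0 | 20.1 |

(readings scatter by 1 percentage point)

- the analysis behind the earlier runs scatters by 1 percentage point, standard deviation

- all flasks from highest to lowest amount of D, in percent of the Q charged, at 1.0 h (north-east / south-east / east / south-west)
- the amount of D, in percent of the Q charged of the flask you put first, at 1.0 h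
- the amount of D, in percent of the Q charged of the flask you put last, at 1.0 h

The curves of the earlier runs bend near a ceiling H, 25.0% for north-east: half of the equivalents of L, as percent of the Q charged. Red at 27.2% is still under its 32.0%, but grey at 10.2% already stands above its 8.00%, by more than the scatter, so H reads as a knee and not a wall. Amber, at 20.1% after 40.0 min against a ceiling of 25.0%, gives an approach time of 24.5 min, which my own reckoning scales inversely with c(Q).

Two extreme flasks can be solved in the head. In a very fast one, D sits at H by the hour. In north-east the approach time is 17.5 min, and in a very slow flask D keeps its starting slope, a straight line that reaches 85.8% there. My reckoning takes the curve H(1 − exp(−t/τ)), with τ the approach time, which stays under both extremes; it is an estimate and no bound, and the grey reading stands above its H. North-east has a reading time well beyond τ and lies near its knee, at 24.2%. South-east, with τ of 56.0 min, reaches 16.4% on that curve. South-west reaches 8.22%, and east, with H of 6.00%, reaches 3.95%. The earlier runs held J at 2 equiv, so this reckoning cannot see J.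

The forecast gives north-east > south-east > south-west > east, with 26% and 2.5%, on the ground that “the plateau is set by the L equivalents”. Its order matches my reckoning, but its two numbers differ from mine.

The flasks give north-east > south-east > south-west > east, with 25.6% and 5.01%.

    Q + E → X + D (k = 0.360 M⁻¹ min⁻¹)
    E + X ⇌ J, settled at all times (K = 9000 M⁻¹)
    X + L ⇌ Z, settled at all times (K = 55000 M⁻¹)
    Q + X ⇌ G, settled at all times (K = 17.0 M⁻¹)

North-east stands at 25.6%, just over its H of 25.0%, and Z there holds 0.0398 M at 1.00 h, close to the 0.0400 M of L charged. With L held at its charged level, east gives 16.6% instead of 5.01%, and left ten times as long it gives 15.7%: the falling level of L and the hour of the reading act together. East left until 4.0 h stands at 10.8%, past its H of 6.00%.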